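**Plan**

- The rings are called A (2-hydroxy-4-methoxy-6-methylbenzoyl end), B (central) and C (methyl ester end), each numbered from its carboxyl-bearing carbon C1. The retrosynthesis cuts the A–B aryl ester, then the B–C aryl ester, then C1–C6 and C2–C3 of ring A.
- Enabling feature: ring A carries C3–H, C4–OMe, C5–H and C6–CH3 in the same order as C3 to C6 of 4-methoxy-6-methyl-2-pyrone. The neighbouring C1 (carboxyl) and C2 (oxygen) correspond to the two alkyne carbons of a 3-methoxypropiolate.
- Forward, ring A is made by pyrone–alkyne cycloaddition with loss of CO2, then unmasked to the free salicylic acid by hydrogenolysis and chelation-controlled demethylation.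
- Rings B and C both come from methyl orsellinate: they are joined as a depside, ring C is methylated at C2–OH, and the ring B phenols are freed.
- The last step esterifies the ring A acid with the unchelated C4–OH of ring B.
- The target has no stereocentre; only regiochemistry has to be controlled (cycloaddition orientation, chelated versus free phenols).

Key step: step 3

Remark: methoxyethyne 4 is assumed to be isolable as a low-boiling liquid handled cold. Lactone 9 is racemic with its bridgehead configuration fixed by the bicycle, so its SMILES carries no descriptors.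

**Route**

Step 1
Reactants: 1 chloroacetaldehyde dimethyl acetal (2-chloro-1,1-dimethoxyethane)
Product: 4 methoxyethyne, via 1-chloro-2-methoxyethene 2 (not isolated), via sodium methoxyacetylide 3 (not isolated)
Conditions: NaNH2 (3.2 equiv), liq. NH3, −33 °C; NH3 evaporated; sat. aq. NaCl, −20 °C; product distilled into a cold trap
Reagents that add atoms: none
Why: Twofold base-induced elimination (methanol, then HCl) with sodium amide in liquid ammonia is the classical preparation of 1-alkoxyalkynes from chloroacetaldehyde acetals, the acetylide salt being protonated on aqueous quench.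

Step 2
Reactants: 4 methoxyethyne; 5 benzyl chloroformate
Product: 7 benzyl 3-methoxyprop-2-ynoate, via lithium methoxyacetylide 6 (not isolated)
Conditions: n-BuLi (1.0 equiv), THF, −78 °C; then cannulated into 5 (1.2 equiv), THF, −78 → 0 °C; chromatography on Et3N-deactivated silica
Reagents that add atoms: none
Why: Deprotonation of the terminal ynol ether and C-acylation of the lithium acetylide with a chloroformate is the standard route to 3-alkoxypropiolates, inverse addition keeping the acetylide from adding to the product.

Step 3
Reactants: 7 benzyl 3-methoxyprop-2-ynoate; 8 4-methoxy-6-methyl-2H-pyran-2-one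
Product: 10 benzyl 2,4-dimethoxy-6-methylbenzoate, via bicyclic lactone 9 (not isolated)
Conditions: 8 (2 equiv), 1,2-dichlorobenzene (1 M), BHT (cat.), Ar, sealed tube, 180 °C
Reagents that add atoms: none
Why: Proposed new method: pyrone 8 should act as the 4π component through C3=C4–C5=C6 and ynoate 7 as the 2π component, the asynchronous [4+2] addition (pyrone C3, the nucleophilic α-carbon of a β-methoxy enoate, bonding to the electrophilic methoxy-bearing β-carbon of the ynoate while pyrone C6 bonds to the ester-bearing carbon) giving bridged lactone 9, which expels CO2 by retro-[4+2] and so aromatises irreversibly. The closest known reaction type is the thermal Diels–Alder/CO2-extrusion of 2-pyrones with acetylenic esters (propiolates, acetylenedicarboxylates) to give benzoates and phthalates; a push–pull 3-alkoxypropiolate has not been shown as the 2π partner. Ring A closes by an intermolecular [4+2] cycloaddition that makes C2–C3 and C1–C6 in one operation, followed by cycloreversion of the lactone bridge. No stereocentre is created in 10, since both bridgeheads of racemic 9 become aromatic carbons. The step needs regioselectivity, secured because the C4 methoxy group (largest HOMO coefficient at pyrone C3) and the ester of the alkyne (largest LUMO coefficient at its β-carbon) direct the carboxyl para to the pyrone methoxy and ortho to the methyl group. It also needs the alkyne to outlast the heating, secured by the methyl ynol ether, which has no β-hydrogen for retro-ene loss of an alkene and is further stabilised by conjugation with the ester.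

Step 4
Reactants: 10 benzyl 2,4-dimethoxy-6-methylbenzoate
Product: 11 2,4-dimethoxy-6-methylbenzoic acid
Conditions: H2 (1 atm), 10% Pd/C, EtOAc, rt
Reagents that add atoms: none
Why: Catalytic hydrogenolysis cleaves the benzyl ester cleanly while the aryl methyl ethers and the arene are inert.

Step 5
Reactants: 11 2,4-dimethoxy-6-methylbenzoic acid
Product: 13 2-hydroxy-4-methoxy-6-methylbenzoic acid, via chloroboron chelate 12 (not isolated)
Conditions: BCl3 (2.5 equiv, 1 M in CH2Cl2), CH2Cl2, −78 → 0 °C; then ice-water
Reagents that add atoms: none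
Why: Chelation-controlled BCl3 demethylation removes only the methyl ether ortho to the carboxyl, because boron bound to the carboxyl oxygen can reach the C2 ether but not the C4 ether.

Step 6
Reactants: 14 methyl orsellinate (methyl 2,4-dihydroxy-6-methylbenzoate)
Product: 16 methyl 2,4-bis(benzyloxy)-6-methylbenzoate, via 4-O-benzyl monoether 15 (not isolated)
Conditions: BnBr (2.5 equiv), K2CO3 (3 equiv), DMF, 70 °C
Reagents that add atoms: benzyl bromide, BrCc1ccccc1
Why: Williamson etherification in DMF alkylates the free C4–OH first and, on heating with excess reagent, the hydrogen-bonded C2–OH as well.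

Step 7
Reactants: 16 methyl 2,4-bis(benzyloxy)-6-methylbenzoate
Product: 18 2,4-bis(benzyloxy)-6-methylbenzoic acid, via potassium carboxylate 17 (not isolated)
Conditions: KOH (5 equiv), DMSO/H2O (4:1), 90 °C; then 1 M HCl, 0 °C
Reagents that add atoms: potassium hydroxide (hydroxide oxygen), [K+].[OH-]
Why: Saponification with poorly solvated hydroxide in aqueous DMSO is the usual answer to 2,6-disubstituted benzoates, and the benzyl ethers are stable to it.

Step 8
Reactants: 18 2,4-bis(benzyloxy)-6-methylbenzoic acid; 14 methyl orsellinate
Product: 20 methyl 4-{[2,4-bis(benzyloxy)-6-methylbenzoyl]oxy}-2-hydroxy-6-methylbenzoate, via mixed trifluoroacetic anhydride 19 (not isolated)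
Conditions: TFAA (2 equiv), toluene, rt
Reagents that add atoms: none
Why: Mixed-anhydride esterification with trifluoroacetic anhydride delivers the hindered, electron-rich aroyl group to the free C4–OH of ring C, the C2–OH being tied up in a hydrogen bond to the methyl ester and unreactive.

Step 9
Reactants: 20 methyl 4-{[2,4-bis(benzyloxy)-6-methylbenzoyl]oxy}-2-hydroxy-6-methylbenzoate
Product: 21 methyl 4-{[2,4-bis(benzyloxy)-6-methylbenzoyl]oxy}-2-methoxy-6-methylbenzoate
Conditions: MeI (3 equiv), K2CO3 (2 equiv), DMF, 40 °C
Reagents that add atoms: iodomethane, CI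
Why: Williamson methylation of the chelated ring C phenol proceeds in DMF, and the depside ester should survive because its carbonyl is shielded by the flanking benzyloxy and methyl groups.

Step 10
Reactants: 21 methyl 4-{[2,4-bis(benzyloxy)-6-methylbenzoyl]oxy}-2-methoxy-6-methylbenzoate
Product: 22 methyl 4-[(2,4-dihydroxy-6-methylbenzoyl)oxy]-2-methoxy-6-methylbenzoate
Conditions: H2 (1 atm), 10% Pd/C, EtOAc/THF, rt
Reagents that add atoms: none
Why: Hydrogenolysis removes both benzyl ethers and leaves the aryl ester, the methyl ester and the methyl ether untouched.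

Step 11
Reactants: 13 2-hydroxy-4-methoxy-6-methylbenzoic acid; 22 methyl 4-[(2,4-dihydroxy-6-methylbenzoyl)oxy]-2-methoxy-6-methylbenzoate
Product: 24 methyl 4-({2-hydroxy-4-[(2-hydroxy-4-methoxy-6-methylbenzoyl)oxy]-6-methylbenzoyl}oxy)-2-methoxy-6-methylbenzoate, via O-acylisourea 23 (not isolated)
Conditions: DCC (1.1 equiv), toluene/Et2O, 0 °C → rt
Reagents that add atoms: none
Why: Carbodiimide esterification through the O-acylisourea should acylate only the ring B C4–OH, because the C2–OH groups of rings A and B are each locked in a hydrogen bond to the adjacent carbonyl and are poor nucleophiles.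

**Compound list**

1 | chloroacetaldehyde dimethyl acetal (2-chloro-1,1-dimethoxyethane) | COC(CCl)OC | starting material
2 | 1-chloro-2-methoxyethene (E/Z mixture) | COC=CCl | intermediate (not isolated)
3 | sodium methoxyacetylide | [Na]C#COC | intermediate (not isolated)
4 | methoxyethyne | COC#C | intermediate
5 | benzyl chloroformate | O=C(Cl)OCc1ccccc1 | starting material
6 | lithium methoxyacetylide | [Li]C#COC | intermediate (not isolated)
7 | benzyl 3-methoxyprop-2-ynoate | COC#CC(=O)OCc1ccccc1 | intermediate
8 | 4-methoxy-6-methyl-2H-pyran-2-one | COC1=CC(=O)OC(C)=C1 | starting material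
9 | benzyl 5,8-dimethoxy-1-methyl-3-oxo-2-oxabicyclo[2.2.2]octa-5,7-diene-6-carboxylate (racemic) | CC12OC(=O)C(C(OC)=C1)C(OC)=C2C(=O)OCc1ccccc1 | intermediate (not isolated)
10 | benzyl 2,4-dimethoxy-6-methylbenzoate | COc1cc(C)c(C(=O)OCc2ccccc2)c(OC)c1 | intermediate
11 | 2,4-dimethoxy-6-methylbenzoic acid | COc1cc(C)c(C(=O)O)c(OC)c1 | intermediate
12 | 2-chloro-7-methoxy-5-methyl-4H-1,3,2-benzodioxaborinin-4-one | COc1cc(C)c2C(=O)OB(Cl)Oc2c1 | intermediate (not isolated)
13 | 2-hydroxy-4-methoxy-6-methylbenzoic acid | COc1cc(C)c(C(=O)O)c(O)c1 | intermediate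
14 | methyl orsellinate (methyl 2,4-dihydroxy-6-methylbenzoate) | COC(=O)c1c(C)cc(O)cc1O | starting material
15 | methyl 4-(benzyloxy)-2-hydroxy-6-methylbenzoate | COC(=O)c1c(C)cc(OCc2ccccc2)cc1O | intermediate (not isolated)
16 | methyl 2,4-bis(benzyloxy)-6-methylbenzoate | COC(=O)c1c(C)cc(OCc2ccccc2)cc1OCc1ccccc1 | intermediate
17 | potassium 2,4-bis(benzyloxy)-6-methylbenzoate | [K+].[O-]C(=O)c1c(C)cc(OCc2ccccc2)cc1OCc1ccccc1 | intermediate (not isolated)
18 | 2,4-bis(benzyloxy)-6-methylbenzoic acid | OC(=O)c1c(C)cc(OCc2ccccc2)cc1OCc1ccccc1 | intermediate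
19 | 2,4-bis(benzyloxy)-6-methylbenzoic trifluoroacetic anhydride | O=C(OC(=O)C(F)(F)F)c1c(C)cc(OCc2ccccc2)cc1OCc1ccccc1 | intermediate (not isolated)
20 | methyl 4-{[2,4-bis(benzyloxy)-6-methylbenzoyl]oxy}-2-hydroxy-6-methylbenzoate | COC(=O)c1c(C)cc(OC(=O)c2c(C)cc(OCc3ccccc3)cc2OCc2ccccc2)cc1O | intermediate
21 | methyl 4-{[2,4-bis(benzyloxy)-6-methylbenzoyl]oxy}-2-methoxy-6-methylbenzoate | COC(=O)c1c(C)cc(OC(=O)c2c(C)cc(OCc3ccccc3)cc2OCc2ccccc2)cc1OC | intermediate
22 | methyl 4-[(2,4-dihydroxy-6-methylbenzoyl)oxy]-2-methoxy-6-methylbenzoate | COC(=O)c1c(C)cc(OC(=O)c2c(C)cc(O)cc2O)cc1OC | intermediate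
23 | O-(2-hydroxy-4-methoxy-6-methylbenzoyl)-N,N'-dicyclohexylisourea | COc1cc(C)c(C(=O)OC(=NC2CCCCC2)NC2CCCCC2)c(O)c1 | intermediate (not isolated)
24 | methyl 4-({2-hydroxy-4-[(2-hydroxy-4-methoxy-6-methylbenzoyl)oxy]-6-methylbenzoyl}oxy)-2-methoxy-6-methylbenzoate (CNP0106353.0) | COC(=O)c1c(C)cc(OC(=O)c2c(C)cc(OC(=O)c3c(C)cc(OC)cc3O)cc2O)cc1OC | target

**Step count and risks**

Total step count: 11. Longest linear sequence: 6 steps (steps 1–5 and 11, or steps 6–11).

Steps most likely to fail:

1. Step 3. The cycloaddition may be slower than thermal oligomerisation of the ynol ether, or the reversed orientation may compete, so that little of the desired benzoate forms. The fallback uses known chemistry and sets out from 14. Exhaustive O-methylation (MeI, K2CO3, DMF, 60 °C) should give methyl 2,4-dimethoxy-6-methylbenzoate F1. Saponification (KOH, DMSO/H2O, 90 °C; then HCl) should then give acid 11, where the route resumes at step 5.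

2. Step 11. Activation of the doubly ortho-substituted acid may be slow enough for O-to-N acyl migration to an N-acylurea, or acylation may spill over to a chelated phenol. The fallback sets out from 13 and masks the ring A phenol. Double benzylation (BnBr, K2CO3, DMF) should give benzyl 2-(benzyloxy)-4-methoxy-6-methylbenzoate F2. Saponification (KOH, DMSO/H2O) should give 2-(benzyloxy)-4-methoxy-6-methylbenzoic acid F3. Coupling of F3 with 22 (TFAA, toluene, rt) should give methyl 4-({4-[(2-(benzyloxy)-4-methoxy-6-methylbenzoyl)oxy]-2-hydroxy-6-methylbenzoyl}oxy)-2-methoxy-6-methylbenzoate F4. Hydrogenolysis (H2, 10% Pd/C, EtOAc) then returns to the route at 24.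

3. Step 9. Alkylation of the hydrogen-bonded phenol may be slow enough for carbonate or phenoxide to cleave or transfer the depside ester. The fallback sets out from 14 and methylates ring C before the rings are joined. Monobenzylation (BnBr 1 equiv, K2CO3, acetone, reflux) is stopped at 15, which is isolated. Methylation (MeI, K2CO3, DMF) should give methyl 4-(benzyloxy)-2-methoxy-6-methylbenzoate F5. Hydrogenolysis (H2, 10% Pd/C) should give methyl 4-hydroxy-2-methoxy-6-methylbenzoate F6. Esterification of F6 with acid 18 (TFAA, toluene, rt) returns to the route at 21.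

**Further compounds**

F1 | step 3 | methyl 2,4-dimethoxy-6-methylbenzoate | COc1cc(C)c(C(=O)OC)c(OC)c1
F2 | step 11 | benzyl 2-(benzyloxy)-4-methoxy-6-methylbenzoate | COc1cc(C)c(C(=O)OCc2ccccc2)c(OCc2ccccc2)c1
F3 | step 11 | 2-(benzyloxy)-4-methoxy-6-methylbenzoic acid | COc1cc(C)c(C(=O)O)c(OCc2ccccc2)c1
F4 | step 11 | methyl 4-({4-[(2-(benzyloxy)-4-methoxy-6-methylbenzoyl)oxy]-2-hydroxy-6-methylbenzoyl}oxy)-2-methoxy-6-methylbenzoate | COC(=O)c1c(C)cc(OC(=O)c2c(C)cc(OC(=O)c3c(C)cc(OC)cc3OCc3ccccc3)cc2O)cc1OC
F5 | step 9 | methyl 4-(benzyloxy)-2-methoxy-6-methylbenzoate | COC(=O)c1c(C)cc(OCc2ccccc2)cc1OC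
F6 | step 9 | methyl 4-hydroxy-2-methoxy-6-methylbenzoate | COC(=O)c1c(C)cc(O)cc1OC
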